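**Retrosynthetic overview**

- Locants: C1 = CH–O-angeloyl, C2=C3(CH3), C4 = CH2, C5 = CH–O-veratroyl, C6 = fusion CH, C7 = fusion C(CH3), C8/C9 = CH2, C10 = C(OH)(i-Pr); seven-membered ring C1–C7, five-membered ring C6–C10. The plan rests on the C1(O)–C2H=C3(CH3) triad lying next to quaternary C7 in the seven-membered ring: removing C2 leaves a trans-fused hydrindan-1-one whose only enolisable side is C3.
- Endgame: C1–O angelate by Mitsunobu inversion of the 1α-alcohol obtained by 1,2-reduction of the C1 ketone; C5 veratrate by acylation.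
- Key disconnection: C1–C2 and C2–C3, a CH2 insertion into the C1=C3 silyl enol ether (cyclopropanation, then FeCl3 opening of the shared bond), enlarging the six-membered ring to seven.
- Hydrindenone: C3=C4 by aldol condensation of a keto aldehyde from a double ozonolysis; C10 carbinol by isopropylcerium addition; C6–C5 by aldol with acrolein; quaternary C7 by copper-catalysed asymmetric conjugate addition to 3-methylcyclopent-2-enone.
- Ring order: five-membered ring (starting material), six-membered ring (step 6), seven-membered ring (step 8).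

Key step: step 8

Remark: the face carrying H6 is called β, so C7–CH3 and C10–OH are α while C5–O, C10–i-Pr and the target C1–O are β; the absolute sense of step 1 is assumed to be set by the choice of ligand antipode, (S) at C7 being required.

Step 1
Reactants: 1 3-methylcyclopent-2-en-1-one; 2 2-bromobut-1-ene
Product: 6 trimethyl{[(3S)-3-(but-1-en-2-yl)-3-methylcyclopent-1-en-1-yl]oxy}silane (silyl enol ether C10=C6; C7 quaternary), via but-1-en-2-yllithium 3 (not isolated), via (but-1-en-2-yl)dimethylaluminium 4 (not isolated), via dimethylaluminium enolate 5 (not isolated)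
Conditions: 2, t-BuLi (2 equiv), Et2O, −78 °C; Me2AlCl, −78 → −30 °C; 1, copper thiophene-2-carboxylate (CuTC, 10 mol %), chiral aminophosphine of the SimplePhos type Ph2P–N[CH(CH3)Ar]2 (11 mol %), Et2O, −30 °C; TMSOTf, Et3N, −30 °C → rt
Reagents that add atoms: trimethylsilyl trifluoromethanesulfonate, C[Si](C)(C)OS(=O)(=O)C(F)(F)F
Why: copper-catalysed asymmetric conjugate addition of an alkenylalane to a β-substituted cyclic enone builds quaternary C7 (the ligand antipode is chosen so that the alkenyl group enters on the face giving 7S), and O-silylation of the aluminium enolate stores the enolate regiochemistry at C10=C6.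

Step 2
Reactants: 6 trimethyl{[(3S)-3-(but-1-en-2-yl)-3-methylcyclopent-1-en-1-yl]oxy}silane; 7 acrolein
Product: 9 (2S,3S)-3-(but-1-en-2-yl)-2-[(1S)-1-hydroxyprop-2-en-1-yl]-3-methylcyclopentan-1-one, via lithium enolate 8 (not isolated)
Conditions: MeLi, THF, 0 °C; 7, −78 °C; aqueous NH4Cl
Reagents that add atoms: none
Why: methyllithium cleaves the O–Si bond to the regiodefined lithium enolate, which undergoes a 1,2-aldol addition to acrolein through a chair Zimmerman–Traxler transition state (ring E-enolate, hence the anti C6/C5 relationship, 5S) on the enolate face opposite the larger but-1-en-2-yl group, so the new C6–C5 bond is trans to that group.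

Step 3
Reactants: 9 (2S,3S)-3-(but-1-en-2-yl)-2-[(1S)-1-hydroxyprop-2-en-1-yl]-3-methylcyclopentan-1-one
Product: 10 (2S,3S)-3-(but-1-en-2-yl)-2-[(1S)-1-(tert-butyldimethylsilyloxy)prop-2-en-1-yl]-3-methylcyclopentan-1-one
Conditions: TBSOTf, 2,6-lutidine, CH2Cl2, −78 °C
Reagents that add atoms: tert-butyldimethylsilyl trifluoromethanesulfonate, CC(C)(C)[Si](C)(C)OS(=O)(=O)C(F)(F)F
Why: silylation of the secondary aldol hydroxyl with a silyl triflate and a hindered pyridine base at low temperature protects it for the organometallic step and is fast enough to outrun retro-aldol cleavage, no stereocentre being touched.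

Step 4
Reactants: 10 (2S,3S)-3-(but-1-en-2-yl)-2-[(1S)-1-(tert-butyldimethylsilyloxy)prop-2-en-1-yl]-3-methylcyclopentan-1-one; 11 isopropylmagnesium chloride
Product: 13 (1R,2S,3S)-3-(but-1-en-2-yl)-2-[(1S)-1-(tert-butyldimethylsilyloxy)prop-2-en-1-yl]-3-methyl-1-(propan-2-yl)cyclopentan-1-ol, via isopropylcerium dichloride 12 (not isolated)
Conditions: 11, anhydrous CeCl3, THF, −78 °C; 10, −78 → 0 °C; aqueous NH4Cl
Reagents that add atoms: none
Why: the weakly basic, non-reducing organocerium reagent adds 1,2 to the hindered, enolisable cyclopentanone on the carbonyl face anti to the adjacent C6 side chain, which places isopropyl β and hydroxyl α at C10 (10R).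

Step 5
Reactants: 13 (1R,2S,3S)-3-(but-1-en-2-yl)-2-[(1S)-1-(tert-butyldimethylsilyloxy)prop-2-en-1-yl]-3-methyl-1-(propan-2-yl)cyclopentan-1-ol
Product: 15 keto aldehyde (C1 ethyl ketone on C7; C4 aldehyde on C5; 5-OTBS; 10α-OH), via bis-ozonide 14 (not isolated)
Conditions: O3, CH2Cl2, −78 °C; PPh3, −78 °C → rt
Reagents that add atoms: ozone, [O-][O+]=O
Why: ozonolysis (Criegee mechanism, reductive work-up) cleaves both terminal alkenes in one operation and so unveils the C1 ethyl ketone and the C4 aldehyde without touching a stereocentre.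

Step 6
Reactants: 15 keto aldehyde
Product: 17 trans-hydrind-3-en-1-one (C1 ketone; C3-methyl; C3=C4; 5β-OTBS; 6β-H; 7α-CH3; 10α-OH; 10β-isopropyl), via β-hydroxy ketone 16 (not isolated)
Conditions: KOH, MeOH, 0 °C → rt
Reagents that add atoms: none
Why: intramolecular aldol condensation in which the only ketone enolate that can form (at C3, since C7 is quaternary) attacks the C4 aldehyde in a 6-(enolendo)-exo-trig closure and E1cB loss of water gives the conjugated C3=C4 enone, the trans ring fusion following from the trans C6/C7 substituents set in step 2.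

Step 7
Reactants: 17 trans-hydrind-3-en-1-one
Product: 18 C1 triethylsilyl enol ether of the trans-hydrindane (C1=C3; 5β-OTBS; 10α-OH)
Conditions: RhCl(PPh3)3 (3 mol %), Et3SiH, toluene, 50 °C
Reagents that add atoms: triethylsilane, CC[SiH](CC)CC
Why: rhodium-catalysed 1,4-hydrosilylation of the enone puts hydrogen on C4 and silicon on oxygen, giving the tetrasubstituted C1=C3 silyl enol ether regiospecifically under neutral conditions, the C5 oxygen being kept as its silyl ether because an allylic carboxylate could be expelled at this stage.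

Step 8
Reactants: 18 C1 triethylsilyl enol ether of the trans-hydrindane; 19 diiodomethane
Product: 22 trans-hydroazulen-1-one (C2=C3 enone; 3-methyl; 5β-OTBS; 6β-H; 7α-CH3; 10α-OH; 10β-isopropyl), via siloxycyclopropane 20 (not isolated), via β-chloro ketone 21 (not isolated)
Conditions: Et2Zn, 19, toluene, 0 °C → rt; crude 20, anhydrous FeCl3 (3 equiv), DMF, 0 °C → rt; crude 21, NaOAc, MeOH, rt → 40 °C
Reagents that add atoms: none
Why: The zinc carbenoid EtZnCH2I formed from Et2Zn and 19 transfers CH2 in a concerted step to the electron-rich C1=C3 enol ether (Simmons–Smith reaction) to give 20; FeCl3 then removes one electron from 20, the radical cation breaks the C1–C3 bond to give the C1 carbonyl (silicon leaves as Et3SiCl) and a tertiary C3 radical that takes chlorine from a second FeCl3 to give 21, and acetate removes HCl by E1cB across C2–C3. The closest known reaction type is the enlargement of cyclohexanone silyl enol ethers to cyclohept-2-enones through siloxycyclopropanes and FeCl3 (Ito–Saegusa ring expansion), including 2-methyl cases that give 3-methylcycloheptenones. The only ring actually closed is the transient cyclopropane, by a [2+1] methylene transfer; the seven-membered ring C1–C7 then arises by fragmentation of the bond shared by the three- and six-membered rings, not by cyclisation, and the new skeletal bonds are C1–C2 and C2–C3. No lasting stereocentre is made, since the cyclopropane carbons (methylene expected on the β-face, anti to the C7 methyl) and the chlorinated C3 are both erased while C5, C6, C7 and C10 are untouched. Two selectivities decide the outcome: the oxidised cyclopropane must break the shared bond, which is favoured because this releases the bicyclic strain and leaves the radical on fully substituted C3, and HCl must be lost into conjugation, which is favoured because only the C2 hydrogens are α to the new ketone. The position of the enol ether is unambiguous because quaternary C7 allows enolisation only towards C3, and the weak base and the silyl ether at C5 guard against vinylogous β-elimination of the C5 oxygen through the acidic C4 hydrogens.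

Step 9
Reactants: 22 trans-hydroazulen-1-one (5β-OTBS)
Product: 23 trans-hydroazulen-1-one 5β,10α-diol (C2=C3 enone)
Conditions: HF·pyridine, pyridine, THF, 0 °C → rt
Reagents that add atoms: none
Why: acidic fluoride cleaves the secondary silyl ether through Si–F bond formation and leaves the enone intact, a basic fluoride source being avoided because the freed C5 hydroxyl stands in a vinylogous aldol relationship to the C1 ketone.

Step 10
Reactants: 23 trans-hydroazulen-1-one 5β,10α-diol; 24 3,4-dimethoxybenzoyl chloride
Product: 25 trans-hydroazulen-1-one 5β-veratrate (C2=C3 enone; 10α-OH)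
Conditions: 24, pyridine, DMAP (catalytic), CH2Cl2, 0 °C → rt
Reagents that add atoms: none
Why: DMAP-catalysed acylation (nucleophilic catalysis) esterifies the secondary C5 hydroxyl with retention under non-enolising conditions, the tertiary C10 hydroxyl being too hindered to react.

Step 11
Reactants: 25 trans-hydroazulen-1-one 5β-veratrate
Product: 26 (1S)-1α-hydroxy-hydroazul-2-ene 5β-veratrate (10α-OH)
Conditions: NaBH4, CeCl3·7H2O, MeOH, −78 → −40 °C
Reagents that add atoms: none
Why: Luche reduction gives clean 1,2-addition to the enone, and hydride enters on the β-face of C1, anti to the pseudo-axial C7 methyl, so the new hydroxyl is α (cis to that methyl), while the aryl ester is untouched at low temperature.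

Step 12
Reactants: 26 (1S)-1α-hydroxy-hydroazul-2-ene 5β-veratrate; 27 angelic acid
Product: 28 target, (1R,5S,6S,7S,10R)-1-angeloyloxy-5-veratroyloxy-hydroazul-2-en-10-ol
Conditions: 27, PPh3, DIAD, toluene, 0 °C → rt
Reagents that add atoms: none
Why: Mitsunobu esterification in which the carboxylate displaces the oxyphosphonium group at allylic C1 with inversion from the β-face (the face anti to the C7 methyl, the same sense as the known inversion of 17β-hydroxy steroids), giving the 1β-angelate; the acid acts only as a nucleophile so its Z alkene is not isomerised, and the tertiary C10 hydroxyl is inert.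

**Compound list**

1 | 3-methylcyclopent-2-en-1-one | CC1=CC(=O)CC1 | starting material
2 | 2-bromobut-1-ene | C=C(Br)CC | starting material
3 | but-1-en-2-yllithium | [Li]C(=C)CC | intermediate
4 | (but-1-en-2-yl)dimethylaluminium | C[Al](C)C(=C)CC | intermediate
5 | dimethylaluminium (3S)-3-(but-1-en-2-yl)-3-methylcyclopent-1-en-1-olate | C[Al](C)OC1=C[C@](C(=C)CC)(C)CC1 | intermediate
6 | trimethyl{[(3S)-3-(but-1-en-2-yl)-3-methylcyclopent-1-en-1-yl]oxy}silane | C[Si](C)(C)OC1=C[C@](C(=C)CC)(C)CC1 | intermediate
7 | acrolein (prop-2-enal) | C=CC=O | starting material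
8 | lithium (3S)-3-(but-1-en-2-yl)-3-methylcyclopent-1-en-1-olate | [Li]OC1=C[C@](C(=C)CC)(C)CC1 | intermediate
9 | (2S,3S)-3-(but-1-en-2-yl)-2-[(1S)-1-hydroxyprop-2-en-1-yl]-3-methylcyclopentan-1-one | C=C[C@H](O)[C@@H]1[C@](C(=C)CC)(C)CCC1=O | intermediate
10 | (2S,3S)-3-(but-1-en-2-yl)-2-[(1S)-1-(tert-butyldimethylsilyloxy)prop-2-en-1-yl]-3-methylcyclopentan-1-one | C=C[C@H](O[Si](C)(C)C(C)(C)C)[C@@H]1[C@](C(=C)CC)(C)CCC1=O | intermediate
11 | isopropylmagnesium chloride | CC(C)[Mg]Cl | starting material
12 | isopropylcerium dichloride | CC(C)[Ce](Cl)Cl | intermediate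
13 | (1R,2S,3S)-3-(but-1-en-2-yl)-2-[(1S)-1-(tert-butyldimethylsilyloxy)prop-2-en-1-yl]-3-methyl-1-(propan-2-yl)cyclopentan-1-ol | C=C[C@H](O[Si](C)(C)C(C)(C)C)[C@@H]1[C@](C(=C)CC)(C)CC[C@@]1(O)C(C)C | intermediate
14 | bis-ozonide of 13 (both C=CH2 units as 1,2,4-trioxolanes; trioxolane carbons C1 and C4 undefined) | C1(OCOO1)[C@H](O[Si](C)(C)C(C)(C)C)[C@@H]2[C@](C3(CC)OCOO3)(C)CC[C@@]2(O)C(C)C | intermediate
15 | keto aldehyde: cyclopentanol 13 with propanoyl (C1) on C7 and formyl (C4) on (5R)-C5(OTBS); 6β-H, 7α-CH3, 10α-OH; in equilibrium with its C10–O lactol | O=C[C@H](O[Si](C)(C)C(C)(C)C)[C@@H]1[C@](C(=O)CC)(C)CC[C@@]1(O)C(C)C | intermediate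
16 | aldol intermediate: trans-hydrindan-1-one with 3-CH3 and 4-OH (C3, C4 undefined), 5β-OTBS, 10α-OH | O=C1C(C)C(O)[C@H](O[Si](C)(C)C(C)(C)C)[C@@H]2[C@]1(C)CC[C@@]2(O)C(C)C | intermediate
17 | trans-hydrind-3-en-1-one: six-membered ring C1(=O)–C3(CH3)=C4–C5–C6–C7, five-membered ring C6–C10; 5β-OTBS, 6β-H, 7α-CH3, 10α-OH, 10β-isopropyl | O=C1C(C)=C[C@H](O[Si](C)(C)C(C)(C)C)[C@@H]2[C@]1(C)CC[C@@]2(O)C(C)C | intermediate
18 | C1 triethylsilyl enol ether (C1=C3) of the trans-hydrindane; 5β-OTBS, 6β-H, 7α-CH3, 10α-OH, 10β-isopropyl | CC[Si](CC)(CC)OC1=C(C)C[C@H](O[Si](C)(C)C(C)(C)C)[C@@H]2[C@]1(C)CC[C@@]2(O)C(C)C | intermediate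
19 | diiodomethane | ICI | starting material
20 | siloxycyclopropane: CH2 (future C2) bridging C1(OSiEt3) and C3(CH3) on the β-face of 18 | CC[Si](CC)(CC)O[C@@]12C[C@]1(C)C[C@H](O[Si](C)(C)C(C)(C)C)[C@@H]3[C@]2(C)CC[C@@]3(O)C(C)C | intermediate
21 | 3-chloro-3-methyl-trans-hydroazulen-1-one (C3 epimers), 5β-OTBS, 10α-OH | O=C1CC(C)(Cl)C[C@H](O[Si](C)(C)C(C)(C)C)[C@@H]2[C@]1(C)CC[C@@]2(O)C(C)C | intermediate
22 | trans-hydroazulen-1-one with C2=C3 enone: 3-CH3, 5β-OTBS, 6β-H, 7α-CH3, 10α-OH, 10β-isopropyl | O=C1C=C(C)C[C@H](O[Si](C)(C)C(C)(C)C)[C@@H]2[C@]1(C)CC[C@@]2(O)C(C)C | intermediate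
23 | trans-hydroazulen-1-one 5β,10α-diol with C2=C3 enone | O=C1C=C(C)C[C@H](O)[C@@H]2[C@]1(C)CC[C@@]2(O)C(C)C | intermediate
24 | 3,4-dimethoxybenzoyl chloride | COc1ccc(C(Cl)=O)cc1OC | starting material
25 | trans-hydroazulen-1-one with C2=C3 enone, 5β-(3,4-dimethoxybenzoate), 10α-OH | O=C1C=C(C)C[C@H](OC(=O)c3ccc(OC)c(OC)c3)[C@@H]2[C@]1(C)CC[C@@]2(O)C(C)C | intermediate
26 | (1S)-1α-alcohol: hydroazul-2-ene-1α,10α-diol 5β-(3,4-dimethoxybenzoate) | O[C@H]1C=C(C)C[C@H](OC(=O)c3ccc(OC)c(OC)c3)[C@@H]2[C@]1(C)CC[C@@]2(O)C(C)C | intermediate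
27 | angelic acid ((Z)-2-methylbut-2-enoic acid) | C/C=C(/C)C(=O)O | starting material
28 | target: (1R,5S,6S,7S,10R)-1β-angeloyloxy-5β-(3,4-dimethoxybenzoyloxy)-hydroazul-2-en-10α-ol | C/C=C(/C)C(=O)O[C@@H]1C=C(C)C[C@H](OC(=O)c2ccc(OC)c(OC)c2)[C@@H]2[C@]1(C)CC[C@@]2(O)C(C)C | target

**Step count**

Total: 12 steps. Longest linear sequence: 12 steps (1 to 28).

**Steps most likely to fail**

1. Step 8 (key step).
 - What may go wrong: methylene transfer to the tetrasubstituted C1=C3 bond, which is flanked by quaternary C7, may be slower than loss of the silyl group to the zinc Lewis acid. The oxidative opening may also be accompanied by over-chlorination or by elimination into the β,γ-position.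
 - Fallback (diazo homologation and dehydrogenation instead of cyclopropane fragmentation): setting out from 18, mild hydrolysis (AcOH, THF/H2O) gives the saturated trans-hydrindan-1-one F1. Me3Al-promoted addition of trimethylsilyldiazomethane (CH2Cl2, −78 → −20 °C), with migration of the less substituted C3, inserts the carbon between C1 and C3 and gives the 2-(trimethylsilyl)cycloheptanone F2. K2CO3 in MeOH desilylates F2 to the cycloheptanone F3. Dehydrogenation with 2-iodoxybenzoic acid (DMSO/toluene, 70 °C) can only occur across C2–C3 because C7 is quaternary, and it returns to the route at 22.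

2. Step 12.
 - What may go wrong: displacement at the neopentylic allylic C1 may be outrun by collapse of the oxyphosphonium ion to a 1,3-diene or by allylic transposition, so that little inverted ester forms.
 - Fallback (reagent-controlled reduction and acylation with retention instead of substitution at C1): setting out from 25, Corey–Bakshi–Shibata reduction with the (S)-2-methyl-oxazaborolidine and catecholborane (toluene, −78 °C) should give the 1β-alcohol F4 directly. This sense is predicted by the usual model with the quaternary C7 side as the large group, and the antipodal catalyst serves as the control. Angelic acid 27 is converted with 2,4,6-trichlorobenzoyl chloride and Et3N into the mixed anhydride F5. F5 acylates F4 in toluene at 80 °C without DMAP, conditions expected to preserve the Z geometry, and returns to the route at 28.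

3. Step 6.
 - What may go wrong: under equilibrating base the α-silyloxy aldehyde may enolise, eroding the C5 configuration, and it is partly held as the lactol with the C10 hydroxyl, so closure is slowed.
 - Fallback (kinetic aldol addition and separate dehydration instead of a one-pot condensation): setting out from 15, LiHMDS (2.2 equiv, THF, −78 °C) deprotonates the hydroxyl and the ethyl ketone, and the enolate adds to the aldehyde at low temperature to give β-hydroxy ketone 16, which is now isolated. MsCl and Et3N (CH2Cl2, 0 °C) convert it into the C4 mesylate F6, the tertiary alcohol not reacting. DBU at room temperature eliminates the mesylate into conjugation and returns to the route at 17.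

**Further compounds**

F1 | step 8 | saturated trans-hydrindan-1-one (3-CH3, C3 undefined; 5β-OTBS; 10α-OH) | O=C1C(C)C[C@H](O[Si](C)(C)C(C)(C)C)[C@@H]2[C@]1(C)CC[C@@]2(O)C(C)C
F2 | step 8 | 2-(trimethylsilyl)-3-methyl-trans-hydroazulan-1-one (C2, C3 undefined; 5β-OTBS; 10α-OH) | O=C1C([Si](C)(C)C)C(C)C[C@H](O[Si](C)(C)C(C)(C)C)[C@@H]2[C@]1(C)CC[C@@]2(O)C(C)C
F3 | step 8 | 3-methyl-trans-hydroazulan-1-one (C3 undefined; 5β-OTBS; 10α-OH) | O=C1CC(C)C[C@H](O[Si](C)(C)C(C)(C)C)[C@@H]2[C@]1(C)CC[C@@]2(O)C(C)C
F4 | step 12 | (1R)-1β-alcohol: hydroazul-2-ene-1β,10α-diol 5β-(3,4-dimethoxybenzoate) | O[C@@H]1C=C(C)C[C@H](OC(=O)c3ccc(OC)c(OC)c3)[C@@H]2[C@]1(C)CC[C@@]2(O)C(C)C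
F5 | step 12 | angelic 2,4,6-trichlorobenzoic anhydride | C/C=C(/C)C(=O)OC(=O)c1c(Cl)cc(Cl)cc1Cl
F6 | step 6 | C4 methanesulfonate of 16 (C3, C4 undefined) | O=C1C(C)C(OS(C)(=O)=O)[C@H](O[Si](C)(C)C(C)(C)C)[C@@H]2[C@]1(C)CC[C@@]2(O)C(C)C
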